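Begin with slowness: in cedar the third step takes 40 min to halve the double product at the charged reagent, and that time lengthens as the reagent is spent, so do not hold it against the run of 50 min as if c(reagent) stood still.

    substrate + reagent → single product (k1 = 0.016 L mol⁻¹ s⁻¹)
    reagent + single product → double product (k2 = 0.0089 L mol⁻¹ s⁻¹)
    reagent + double product → triple product (k3 = 0.0029 L mol⁻¹ s⁻¹)
    substrate → decomposition product (k4 = 2.0 × 10⁻⁷ s⁻¹)
    substrate ⇌ dormant form (K5 = 0.86, k5 = 1.4 × 10⁻⁴ s⁻¹)

- cedar: substrate 0.10 M; reagent 0.100 M; time 50 min
- birch: substrate 0.10 M; reagent 0.160 M; time 50 min

1. which of these there is most of at the end, counted by the substrate in it, cedar (double product / substrate / single product / triple product)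
2. which of these there is most of at the end, counted by the substrate in it, birch (double product / substrate / single product / triple product)
3. how much there is at the end of the one of these that leads, in percent of the substrate charged: cedar
4. how much there is at the end of the one of these that leads, in percent of the substrate charged: birch

Find the concentration that sets the order of the rates. It is c(reagent), which stands in each of the three product steps. Now divide the first step's rate by the second's: c(reagent) cancels, leaving c(substrate) over c(single product) times the selectivity factor, the first rate constant over the second, 1.80. While that product exceeds one, single product rises.

Since reagent stands in the three product steps, reckon them in exposure: the first rate constant times mean c(reagent) times the run. Guess the mean as a quarter of the charge in cedar and a third in birch, then test the guess against the reagent spent.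

Cedar: exposure 1.20, substrate 30.1 %, single product 47.7 %, double product 19.9 %, triple product 2.28 %.

Birch: exposure 2.56, substrate 7.73 %, single product 36.8 %, double product 44.0 %, triple product 11.5 %.

These figures spend 94.3 % of the reagent in cedar and 99.5 % in birch, so both stay inside the charge.

The weak link is the dormant form, left out so far. In cedar the first step starts 11 times faster than the forward dormant step, so take the share 8.75 % off each product, and in birch 5.47 %.

Commit to single product at 43.6 % in cedar, and double product at 41.6 % in birch.

The forecast, which set out to “use the mean reagent level to move material along the chain”, named single product at 44 % in cedar and double product at 41.5 % in birch, slightly apart from my figures.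

The flask gives single product at 44.1 % in cedar and double product at 41.5 % in birch, as the forecast said. Apply the selectivity factor to the end of cedar, where substrate stands at 20.3 % and single product at 44.1 %: the ratio is 0.827, less than one, and cedar holds 43.4 % of single product at 500 min. In birch, from 7.32 % and 35.8 %, the ratio is 0.368, lower than in cedar, and single product stands at 30.2 % at 500 min.

The constants used here were drawn at random within sensible limits, and the outcome is calculated.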